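The route rests on cutting ring C (the right-hand cyclohexane) between the tertiary carbinol carbon C11' and its methyl-bearing neighbour C10'. That C(OH)–CH(CH3) pair is a ketone and a vinyl group in disguise. Hydrogen-atom transfer to the vinyl group gives the secondary C10' radical, which closes ring C 6-exo onto the C11' ketone and sets both new stereocentres under control of the trans-fused oxepane (ring D) and its axial angular methyl group. The precursor is a seco-triterpenoid 1,5-diketone in which rings A, B and D are already in place; it is assembled from two epoxide-cascade products by a Mukaiyama–Michael reaction.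

Key step: step 15

Labels: carbons are numbered as in squalene, C2–C12 in the left half and C2'–C12' in the right half; ring A = left oxepane, ring B = left cyclohexane, ring C = right cyclohexane, ring D = right oxepanone.
Assumption: the enantiomer of the D-fructose-derived epoxidation ketone (otherwise made from L-sorbose) is taken as a purchasable catalyst.

**Left fragment (rings A and B)**

Step 1
Reactants: 1 geraniol
Product: 2 (2S,3S)-2,3-epoxygeraniol
Conditions: Ti(OiPr)4 (5 mol %), L-(+)-diethyl tartrate (6 mol %), t-BuOOH, 4 Å molecular sieves, CH2Cl2, −20 °C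
Reagents that add atoms: tert-butyl hydroperoxide, CC(C)(C)OO
Why: Sharpless asymmetric epoxidation of the allylic alcohol; the L-(+)-tartrate titanium complex delivers oxygen to one face of the 2,3-alkene and sets the epoxide carbons that become C7 and (after inversion in step 5) C6.

Step 2
Reactants: 2 (2S,3S)-2,3-epoxygeraniol
Product: 3 (2S,3S,6R)-2,3:6,7-diepoxy-3,7-dimethyloctan-1-ol
Conditions: D-fructose-derived ketone catalyst (30 mol %), KHSO5 (as Oxone), K2CO3, Bu4NHSO4, MeCN/CH2(OMe)2/aq. Na2B4O7 buffer, 0 °C
Reagents that add atoms: potassium peroxymonosulfate, [K+].[O-]S(=O)(=O)OO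
Why: Shi epoxidation of the remaining trisubstituted alkene through a spiro dioxirane transition state; the D-fructose-derived ketone should give the (R)-epoxide carbon that becomes C3, by reagent control.

Step 3
Reactants: 3 (2S,3S,6R)-2,3:6,7-diepoxy-3,7-dimethyloctan-1-ol
Product: 4 1-iodo-2,3:6,7-diepoxy-3,7-dimethyloctane (the three stereocentres of 3 unchanged)
Conditions: PPh3, I2, imidazole, CH2Cl2, 0 °C
Reagents that add atoms: iodine, II
Why: Appel-type iodination of the primary alcohol under neutral conditions that leave both epoxides intact; no stereocentre is touched.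

Step 4
Reactants: 4 1-iodo-2,3:6,7-diepoxy-3,7-dimethyloctane; 5 allyl acetoacetate
Product: 7 allyl (6S,7S,10R)-6,7:10,11-diepoxy-7,11-dimethyl-3-oxododecanoate, via dilithium dianion of allyl acetoacetate 6 (not isolated)
Conditions: LiN(iPr)2 (2.1 equiv), THF, 0 °C; then 4, −78 → 0 °C; aq. NH4Cl
Reagents that add atoms: none
Why: γ-Alkylation of the acetoacetate dianion at its more reactive terminal carbon by SN2 displacement of the primary iodide, which should be faster than epoxide opening; no stereocentre is touched.

Step 5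
Reactants: 7 allyl (6S,7S,10R)-6,7:10,11-diepoxy-7,11-dimethyl-3-oxododecanoate
Product: 10 allyl (3R,5aS,6S,9aS)-3-hydroxy-2,2,5a-trimethyl-7-oxodecahydro-1-benzoxepine-6-carboxylate, via O-silyl enol ether of the keto ester 8 (not isolated), via O-silylated bicycle 9 (not isolated)
Conditions: Me3SiOTf (2.5 equiv), 2,6-di-tert-butyl-4-methylpyridine, CH2Cl2, −78 °C; then Bu4NF, AcOH, THF, 0 °C
Reagents that add atoms: none
Why: Epoxide-opening cascade (tandem oxa- and carbacyclisation) with an enol silane terminator: the silyl triflate activates the terminal epoxide, the internal epoxide oxygen attacks its tertiary carbon to give a bicyclic epoxonium ion (ring A), and the enol carbon C11 opens this at tertiary C6 with inversion through a chair transition state (ring B), so that C3 and C7 are kept from the epoxides, C6 is set anti to the oxygen (trans ring fusion) and the ester at C11 ends equatorial.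

Step 6
Reactants: 10 allyl (3R,5aS,6S,9aS)-3-hydroxy-2,2,5a-trimethyl-7-oxodecahydro-1-benzoxepine-6-carboxylate
Product: 11 allyl (3R,5aS,6S,9aS)-3-acetoxy-2,2,5a-trimethyl-7-oxodecahydro-1-benzoxepine-6-carboxylate
Conditions: Ac2O, pyridine, DMAP (cat.), CH2Cl2, rt
Reagents that add atoms: acetic anhydride, CC(=O)OC(C)=O
Why: Standard acylation of the only hydroxyl group (secondary, C3); the keto ester should not be O-acylated under these mild conditions.

Step 7
Reactants: 11 allyl (3R,5aS,6S,9aS)-3-acetoxy-2,2,5a-trimethyl-7-oxodecahydro-1-benzoxepine-6-carboxylate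
Product: 14 (3R,5aS,9aS)-2,2,5a-trimethyl-6-methylidene-7-oxodecahydro-1-benzoxepin-3-yl acetate, via β-keto acid 12 (not isolated), via aminomethyl keto acid 13 (not isolated)
Conditions: Pd(PPh3)4 (5 mol %), morpholine, THF, rt; then aq. HCHO, AcOH, 50 °C
Reagents that add atoms: formaldehyde, C=O
Why: Tsuji–Trost-type deallylation by zerovalent palladium with morpholine as allyl acceptor gives the β-keto acid, which undergoes a decarboxylative Mannich methylenation, so the exocyclic enone forms regiospecifically at the carbon that carried the carboxyl group (C11; the new CH2 is C12).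

**Right fragment (ring D)**

Step 8
Reactants: 15 triethyl phosphonoacetate; 16 5-bromo-2-methylpent-2-ene
Product: 17 ethyl 2-(diethoxyphosphoryl)-6-methylhept-5-enoate
Conditions: NaH, DMSO, rt → 60 °C
Reagents that add atoms: none
Why: SN2 alkylation of the sodium phosphonoacetate anion with the primary bromide; no stereocentre.

Step 9
Reactants: 17 ethyl 2-(diethoxyphosphoryl)-6-methylhept-5-enoate; 18 pent-4-enal
Product: 19 ethyl (2E)-2-(4-methylpent-3-en-1-yl)hepta-2,6-dienoate
Conditions: NaH, DME, 0 → 60 °C; E isomer separated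
Reagents that add atoms: none
Why: Horner–Wadsworth–Emmons olefination; the stabilised α-branched phosphonate should give mainly the E-enoate (ester trans to the butenyl chain), the geometry that later fixes the relative configuration of C6' and C7'.

Step 10
Reactants: 19 ethyl (2E)-2-(4-methylpent-3-en-1-yl)hepta-2,6-dienoate
Product: 20 (3E)-2-methyl-3-(4-methylpent-3-en-1-yl)octa-3,7-dien-2-ol
Conditions: MeMgBr (3 equiv), THF, 0 °C → rt
Reagents that add atoms: methylmagnesium bromide, C[Mg]Br
Why: Double 1,2-addition of the Grignard reagent to the α-branched enoate gives the tertiary allylic alcohol whose two methyl groups later supply the C6' methyl group and C12'.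

Step 11
Reactants: 20 (3E)-2-methyl-3-(4-methylpent-3-en-1-yl)octa-3,7-dien-2-ol
Product: 21 2-[(2R,3S)-3-(but-3-en-1-yl)-2-{2-[(2S)-3,3-dimethyloxiran-2-yl]ethyl}oxiran-2-yl]propan-2-ol
Conditions: enantiomer of the D-fructose-derived ketone catalyst (2 × 30 mol %), KHSO5 (as Oxone), K2CO3, Bu4NHSO4, MeCN/CH2(OMe)2/aq. Na2B4O7 buffer, 0 °C
Reagents that add atoms: potassium peroxymonosulfate, [K+].[O-]S(=O)(=O)OO
Why: Shi epoxidation of both trisubstituted alkenes (the monosubstituted alkene is inert to the dioxirane); the enantiomeric ketone should attack the face that gives the (2R,3S)-oxirane (future C6' and C7') and the (S)-terminal epoxide, whose configuration is erased in step 18.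

Step 12
Reactants: 21 2-[(2R,3S)-3-(but-3-en-1-yl)-2-{2-[(2S)-3,3-dimethyloxiran-2-yl]ethyl}oxiran-2-yl]propan-2-ol
Product: 23 1-[(3S,6R,7S)-7-(but-3-en-1-yl)-2,2,6-trimethyl-3-(triethylsilyloxy)oxepan-6-yl]ethan-1-one, via triethylsilyl ether of the diepoxy alcohol 22 (not isolated)
Conditions: Et3SiOTf (2.2 equiv), 2,6-di-tert-butyl-4-methylpyridine, CH2Cl2, −78 → −40 °C; aq. NaHCO3
Reagents that add atoms: triethylsilyl trifluoromethanesulfonate, CC[Si](CC)(CC)OS(=O)(=O)C(F)(F)F
Why: Proposed new method: the silyl triflate first silylates the tertiary hydroxyl and then activates the less hindered terminal epoxide, whose tertiary carbon is attacked by the oxygen of the internal epoxide through a six-membered transition state to give a bicyclic epoxonium ion; this opens at tertiary C6' with a concerted anti 1,2-shift of a methyl group from the adjacent silyloxy carbon (semipinacol), which closes the oxepane (ring D), sets the quaternary centre C6' with inversion and turns the carbinol carbon into the methyl ketone C11', while C7' keeps its oxygen; the closest known reaction types are the endo-selective Lewis-acid cascade of 1,5-diepoxides through epoxonium ions and the Lewis-acid semipinacol rearrangement of 2,3-epoxy silyl ethers, which have not been combined.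

Step 13
Reactants: 23 1-[(3S,6R,7S)-7-(but-3-en-1-yl)-2,2,6-trimethyl-3-(triethylsilyloxy)oxepan-6-yl]ethan-1-one
Product: 24 trimethylsilyl enol ether of 23 (1-(trimethylsilyloxy)vinyl group at C6')
Conditions: Me3SiOTf, Et3N, CH2Cl2, 0 °C
Reagents that add atoms: trimethylsilyl trifluoromethanesulfonate, C[Si](C)(C)OS(=O)(=O)C(F)(F)F
Why: Soft enolisation of the methyl ketone, which has only one enolisable side, gives the silyl enol ether needed as the nucleophile.

**Fragment union and end game**

Step 14
Reactants: 24 trimethylsilyl enol ether of 23; 14 (3R,5aS,9aS)-2,2,5a-trimethyl-6-methylidene-7-oxodecahydro-1-benzoxepin-3-yl acetate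
Product: 26 seco-1,5-diketone (rings A, B and D closed; C10 ketone; C11–CH2CH2–C(=O)–C6' chain; but-3-enyl group on C7'), via trimethylsilyl enol ether of the adduct 25 (not isolated)
Conditions: Me3SiNTf2 (5 mol %), CH2Cl2, −78 °C; then 0.5 M HCl, THF, 0 °C
Reagents that add atoms: none
Why: Mukaiyama–Michael addition of the silyl enol ether to the unhindered methylidene terminus of the enone forms the C12–C12' bond, and axial protonation of the ring-B silyl enol ether anti to the axial C6 methyl group on hydrolysis should set C11 with the side chain equatorial (also the thermodynamic epimer).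

Step 15
Reactants: 26 seco-1,5-diketone
Product: 27 ring-C closed hydroxy ketone (C11' tertiary alcohol, C10' methyl, C10 ketone, C3 acetate, C3' triethylsilyl ether)
Conditions: Fe(acac)3 (30 mol %), PhSiH3, EtOH/HOCH2CH2OH, 60 °C, under Ar
Reagents that add atoms: none
Why: A trivalent iron hydride formed from Fe(acac)3 and PhSiH3 transfers a hydrogen atom to the terminal carbon of the only alkene, the secondary C10' radical adds to the C11' ketone, and the alkoxy radical is reduced by divalent iron and protonated by ethanol. The closest known reaction type is the hydrogen-atom-transfer-initiated radical cyclisation of alkene-tethered ketones to tertiary cycloalkanols. Ring C closes in the 6-exo-trig mode onto the carbonyl carbon through a chair transition state whose trans ring fusion is already fixed by C6' and C7'. C10' is controlled by the axial C6' methyl group (an axial C10' methyl would be syn-pentane to it, so it goes equatorial), and C11' by the preference of the CH2CH2 chain over the small oxygen for the equatorial position, which should leave the hydroxyl axial and cis to the new methyl group. The step needs chemoselectivity for the C11' ketone over the C10 ketone and a single reactive alkene: C10 cannot be reached through a small ring, and the ring-B methylidene, which would also accept a hydrogen atom, is deliberately introduced only in step 16.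

Step 16
Reactants: 27 ring-C closed hydroxy ketone
Product: 28 3'-O-triethylsilyl ether of the 3'-alcohol 29 (ring-B methylidene in place)
Conditions: Zn, CH2Br2, TiCl4, THF/CH2Cl2, 0 °C → rt
Reagents that add atoms: dibromomethane, BrCBr
Why: Takai–Lombardo methylenation converts the hindered, enolisable ring-B ketone into the methylidene group without epimerising C11 and should leave the acetate, the silyl ether and the tertiary alcohol untouched.

Step 17
Reactants: 28 3'-O-triethylsilyl ether
Product: 29 (3'S)-3'-alcohol (target with CH–OH in place of the ring-D ketone)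
Conditions: HF·pyridine, pyridine, THF, 0 °C → rt
Reagents that add atoms: none
Why: Fluoride-mediated cleavage of the secondary triethylsilyl ether under buffered conditions that spare the acetate, the tertiary alcohol and the methylidene group.

Step 18
Reactants: 29 (3'S)-3'-alcohol
Product: 30 target
Conditions: Dess–Martin periodinane, NaHCO3, CH2Cl2, rt
Reagents that add atoms: none
Why: Dess–Martin oxidation of the only secondary alcohol to the ring-D ketone; the tertiary alcohol, the acetate and the alkene are inert.

**Compound list**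

1 | geraniol | CC(C)=CCC/C(C)=C/CO | starting material
2 | (2S,3S)-2,3-epoxygeraniol | OC[C@@H]1O[C@@]1(C)CCC=C(C)C | intermediate
3 | (2S,3S,6R)-2,3:6,7-diepoxy-3,7-dimethyloctan-1-ol | OC[C@@H]1O[C@@]1(C)CC[C@H]1OC1(C)C | intermediate
4 | 1-iodo-2,3:6,7-diepoxy-3,7-dimethyloctane (configuration of 3) | IC[C@@H]1O[C@@]1(C)CC[C@H]1OC1(C)C | intermediate
5 | allyl acetoacetate | CC(=O)CC(=O)OCC=C | starting material
6 | dilithium dianion of allyl acetoacetate | [Li+].[Li+].C=C([O-])C=C([O-])OCC=C | intermediate
7 | allyl (6S,7S,10R)-6,7:10,11-diepoxy-7,11-dimethyl-3-oxododecanoate | C=CCOC(=O)CC(=O)CC[C@@H]1O[C@@]1(C)CC[C@H]1OC1(C)C | intermediate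
8 | (Z)-O-trimethylsilyl enol ether of 7 | C=CCOC(=O)/C=C(\O[Si](C)(C)C)CC[C@@H]1O[C@@]1(C)CC[C@H]1OC1(C)C | intermediate
9 | 3-O-trimethylsilyl ether of 10 | O=C1CC[C@@H]2OC(C)(C)[C@H](O[Si](C)(C)C)CC[C@@]2(C)[C@@H]1C(=O)OCC=C | intermediate
10 | allyl (3R,5aS,6S,9aS)-3-hydroxy-2,2,5a-trimethyl-7-oxodecahydro-1-benzoxepine-6-carboxylate | O=C1CC[C@@H]2OC(C)(C)[C@H](O)CC[C@@]2(C)[C@@H]1C(=O)OCC=C | intermediate
11 | allyl (3R,5aS,6S,9aS)-3-acetoxy-2,2,5a-trimethyl-7-oxodecahydro-1-benzoxepine-6-carboxylate | O=C1CC[C@@H]2OC(C)(C)[C@H](OC(C)=O)CC[C@@]2(C)[C@@H]1C(=O)OCC=C | intermediate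
12 | β-keto acid from 11 (free 6-carboxylic acid) | O=C1CC[C@@H]2OC(C)(C)[C@H](OC(C)=O)CC[C@@]2(C)[C@@H]1C(=O)O | intermediate
13 | 6-(morpholin-4-ylmethyl) derivative of 12 | O=C1CC[C@@H]2OC(C)(C)[C@H](OC(C)=O)CC[C@@]2(C)C1(CN1CCOCC1)C(=O)O | intermediate
14 | (3R,5aS,9aS)-2,2,5a-trimethyl-6-methylidene-7-oxodecahydro-1-benzoxepin-3-yl acetate | O=C1CC[C@@H]2OC(C)(C)[C@H](OC(C)=O)CC[C@@]2(C)C1=C | intermediate
15 | triethyl phosphonoacetate | CCOC(=O)CP(=O)(OCC)OCC | starting material
16 | 5-bromo-2-methylpent-2-ene | CC(C)=CCCBr | starting material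
17 | ethyl 2-(diethoxyphosphoryl)-6-methylhept-5-enoate | CCOC(=O)C(CCC=C(C)C)P(=O)(OCC)OCC | intermediate
18 | pent-4-enal | C=CCCC=O | starting material
19 | ethyl (2E)-2-(4-methylpent-3-en-1-yl)hepta-2,6-dienoate | CCOC(=O)/C(=C/CCC=C)CCC=C(C)C | intermediate
20 | (3E)-2-methyl-3-(4-methylpent-3-en-1-yl)octa-3,7-dien-2-ol | CC(C)(O)/C(=C/CCC=C)CCC=C(C)C | intermediate
21 | 2-[(2R,3S)-3-(but-3-en-1-yl)-2-{2-[(2S)-3,3-dimethyloxiran-2-yl]ethyl}oxiran-2-yl]propan-2-ol | CC(C)(O)[C@@]1(O[C@H]1CCC=C)CC[C@@H]1OC1(C)C | intermediate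
22 | triethylsilyl ether of 21 | CC(C)(O[Si](CC)(CC)CC)[C@@]1(O[C@H]1CCC=C)CC[C@@H]1OC1(C)C | intermediate
23 | 1-[(3S,6R,7S)-7-(but-3-en-1-yl)-2,2,6-trimethyl-3-(triethylsilyloxy)oxepan-6-yl]ethan-1-one | C=CCC[C@@H]1OC(C)(C)[C@@H](O[Si](CC)(CC)CC)CC[C@@]1(C)C(C)=O | intermediate
24 | trimethylsilyl enol ether of 23 | C=CCC[C@@H]1OC(C)(C)[C@@H](O[Si](CC)(CC)CC)CC[C@@]1(C)C(=C)O[Si](C)(C)C | intermediate
25 | ring-B (C10–O) trimethylsilyl enol ether of 26 | C[Si](C)(C)OC1=C(CCC(=O)[C@]2(C)CC[C@H](O[Si](CC)(CC)CC)C(C)(C)O[C@H]2CCC=C)[C@]2(C)CC[C@@H](OC(C)=O)C(C)(C)O[C@H]2CC1 | intermediate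
26 | seco-1,5-diketone (C10 and C11' ketones, C3 acetate, C3' triethylsilyl ether, but-3-enyl on C7') | O=C1CC[C@@H]2OC(C)(C)[C@H](OC(C)=O)CC[C@@]2(C)[C@@H]1CCC(=O)[C@]1(C)CC[C@H](O[Si](CC)(CC)CC)C(C)(C)O[C@H]1CCC=C | intermediate
27 | ring-C closed hydroxy ketone (C10 ketone, (10'S,11'S)) | O=C1CC[C@@H]2OC(C)(C)[C@H](OC(C)=O)CC[C@@]2(C)[C@@H]1CC[C@]1(O)[C@@H](C)CC[C@@H]2OC(C)(C)[C@@H](O[Si](CC)(CC)CC)CC[C@]21C | intermediate
28 | 3'-O-triethylsilyl ether of 29 | C=C1CC[C@@H]2OC(C)(C)[C@H](OC(C)=O)CC[C@@]2(C)[C@@H]1CC[C@]1(O)[C@@H](C)CC[C@@H]2OC(C)(C)[C@@H](O[Si](CC)(CC)CC)CC[C@]21C | intermediate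
29 | (3'S)-3'-alcohol (3'-deoxo-3'-hydroxy target) | C=C1CC[C@@H]2OC(C)(C)[C@H](OC(C)=O)CC[C@@]2(C)[C@@H]1CC[C@]1(O)[C@@H](C)CC[C@@H]2OC(C)(C)[C@@H](O)CC[C@]21C | intermediate
30 | target | C=C1CC[C@@H]2OC(C)(C)[C@H](OC(C)=O)CC[C@@]2(C)[C@@H]1CC[C@]1(O)[C@@H](C)CC[C@@H]2OC(C)(C)C(=O)CC[C@]21C | target

**Step count and risks**

Total step count: 18. Longest linear sequence: 12 steps (steps 1–7, then 14–18); the right fragment takes 6 steps (8–13).

Steps most likely to fail:

1. Step 12 (proposed new method). The silyl triflate may ionise the hindered internal epoxide first, so that the semipinacol shift runs before ring D is closed and the liberated C7' oxygen later closes 6-exo to a tetrahydropyran. Proton loss from the C6' cation instead of methyl migration is a second possibility. Fallback, using known reactions one at a time, from 20 back to 23: hydroxyl-directed asymmetric epoxidation of the allylic alkene of 20 (Hf(OtBu)4, chiral bis-hydroxamic acid ligand, cumene hydroperoxide) should give the mono-epoxide F1. Silylation (Et3SiOTf, 2,6-lutidine) gives F2. Lewis-acid semipinacol rearrangement of this 2,3-epoxy silyl ether (TiCl4, CH2Cl2, −78 °C, aqueous work-up) gives the β-hydroxy ketone F3. Shi epoxidation of the remaining trisubstituted alkene (enantiomeric ketone catalyst, KHSO5, 0 °C) gives F4. Acid-promoted 7-endo opening of the epoxide at its tertiary carbon by the C7' hydroxyl (camphorsulfonic acid, CH2Cl2) gives the oxepanol F5, to be separated from the 6-exo isomer. Silylation (Et3SiOTf, 2,6-lutidine) gives 23.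

2. Step 15 (key step). Facial selectivity at the C11' carbonyl may be poor (side chain axial instead of equatorial), or the C10' radical may be reduced before it cyclises. Fallback from 26 back to 28: the ring-B ketone of 26 is methylenated first (Zn, CH2Br2, TiCl4; the neopentyl-type C11' ketone should be too hindered) to give F6. Cp2Ti(PMe3)2 (divalent titanium) then couples the C11' ketone with the monosubstituted alkene to the oxatitanacyclopentane F7, in which oxygen and the CH2 group are necessarily cis on ring C; the 1,1-disubstituted ring-B methylidene is expected not to insert. Protonolysis (aq. HCl) gives 28.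

3. Step 7. The β-keto acid may lose CO2 before the Mannich step, which would destroy the regiochemical handle at C11 and give the plain ketone. Fallback from 11 and 24 back to 26, with the roles of the partners reversed: 24 reacts with dimethylmethyleneiminium iodide to give the Mannich base F8. Heating F8 with 11 and Cs2CO3 in MeCN releases the vinyl ketone F9 in the flask (loss of dimethylamine), and the β-keto ester anion of 11 adds to it in a Michael reaction to give the quaternary allyl β-keto ester F10. Pd(PPh3)4 with HCO2H/Et3N (zerovalent palladium) removes the allyl ester with loss of CO2 and gives 26 after equilibration at C11; the ring-B ketone is then carried on as in steps 15–18.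

Further compounds
F1 | step 12 | 2-[(2R,3S)-3-(but-3-en-1-yl)-2-(4-methylpent-3-en-1-yl)oxiran-2-yl]propan-2-ol | CC(C)(O)[C@@]1(O[C@H]1CCC=C)CCC=C(C)C
F2 | step 12 | triethylsilyl ether of F1 | CC(C)(O[Si](CC)(CC)CC)[C@@]1(O[C@H]1CCC=C)CCC=C(C)C
F3 | step 12 | (3R,4S)-4-hydroxy-3-methyl-3-(4-methylpent-3-en-1-yl)oct-7-en-2-one | C=CCC[C@H](O)[C@@](C)(CCC=C(C)C)C(C)=O
F4 | step 12 | (3R,4S)-3-{2-[(2S)-3,3-dimethyloxiran-2-yl]ethyl}-4-hydroxy-3-methyloct-7-en-2-one | C=CCC[C@H](O)[C@@](C)(CC[C@@H]1OC1(C)C)C(C)=O
F5 | step 12 | 1-[(3S,6R,7S)-7-(but-3-en-1-yl)-3-hydroxy-2,2,6-trimethyloxepan-6-yl]ethan-1-one | C=CCC[C@@H]1OC(C)(C)[C@@H](O)CC[C@@]1(C)C(C)=O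
F6 | step 15 | 26 with the ring-B ketone replaced by a methylidene group | C=C1CC[C@@H]2OC(C)(C)[C@H](OC(C)=O)CC[C@@]2(C)[C@@H]1CCC(=O)[C@]1(C)CC[C@H](O[Si](CC)(CC)CC)C(C)(C)O[C@H]1CCC=C
F7 | step 15 | bis(cyclopentadienyl) oxatitanacyclopentane spanning O–C11' and C10'–CH2 | C=C1CC[C@@H]2OC(C)(C)[C@H](OC(C)=O)CC[C@@]2(C)[C@@H]1CC[C@]1(O3)[C@@H](C[Ti]3(C3C=CC=C3)(C3C=CC=C3))CC[C@@H]2OC(C)(C)[C@@H](O[Si](CC)(CC)CC)CC[C@]21C
F8 | step 7 | 3-(dimethylamino)propanoyl analogue of 23 (Mannich base) | CN(C)CCC(=O)[C@]1(C)CC[C@H](O[Si](CC)(CC)CC)C(C)(C)O[C@H]1CCC=C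
F9 | step 7 | vinyl ketone analogue of 23 (prop-2-enoyl group at C6') | C=CC(=O)[C@]1(C)CC[C@H](O[Si](CC)(CC)CC)C(C)(C)O[C@H]1CCC=C
F10 | step 7 | Michael adduct of 11 and F9 (C11 quaternary, allyl ester retained) | C=CCOC(=O)C1(CCC(=O)[C@]2(C)CC[C@H](O[Si](CC)(CC)CC)C(C)(C)O[C@H]2CCC=C)C(=O)CC[C@@H]2OC(C)(C)[C@H](OC(C)=O)CC[C@@]12C
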